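**Assumption:** (−)-menthone is bought as the (2S,5R) isomer at ≥98% purity (any isomenthone in it lowers the ee of everything downstream), and magnolol is bought as such.

## Retrosynthetic overview

- The aryl–C3 bond and its configuration come from an aromatic Claisen ([3,3]) shift of a tertiary allyl aryl ether, so the stereochemical problem becomes that of one C–O bond.
- That tertiary C1–O bond is made by an anti-SN2' aryloxylation of a cis-piperityl trichloroacetimidate with magnolol (key step; it fixes both regiochemistry and configuration).
- The imidate comes from cis-piperitol, from (S)-piperitone, from (−)-menthone, which supplies the isopropyl stereocentre.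
- No ring is formed: the cyclohexene ring is that of menthone and both benzene rings are those of magnolol.

## Route

**Step 1**
Reactants: 1 (−)-menthone
Product: 4 (S)-piperitone, via lithium enolate 2 (not isolated), via silyl enol ether 3 (not isolated)
Conditions: LiN(i-Pr)2, THF, −78 °C; TMSCl, −78 to 0 °C; then Pd(OAc)2 (10 mol %), O2 (1 atm), DMSO, 25 °C
Reagents that add atoms: none
Why: Kinetic deprotonation takes the CH2 α-proton and leaves the isopropyl-bearing centre untouched, and the silyl enol ether then undergoes Saegusa–Ito oxidation (palladium enolate, β-hydride elimination) to the enone; no new stereocentre is made.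

**Step 2**
Reactants: 4 (S)-piperitone
Product: 5 cis-piperitol
Conditions: LiBH(s-Bu)3, THF, −78 °C; then NaOH, H2O2, H2O, 0 °C
Reagents that add atoms: none
Why: The bulky hydride (L-Selectride reduction) adds 1,2 to the β-substituted enone from the face opposite the adjacent isopropyl group, so the new carbinol centre (R) carries OH cis to isopropyl.

**Step 3**
Reactants: 5 cis-piperitol
Product: 6 cis-piperityl trichloroacetimidate
Conditions: Cl3CCN, DBU (10 mol %), CH2Cl2, 0 °C; used crude after filtration through Et3N-deactivated silica
Reagents that add atoms: trichloroacetonitrile, N#CC(Cl)(Cl)Cl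
Why: Base-catalysed addition of the alcohol to the nitrile (trichloroacetimidate formation) leaves the carbinol C–O bond and both stereocentres untouched.

**Step 4**
Reactants: 6 cis-piperityl trichloroacetimidate; 7 magnolol
Product: 8 tertiary allyl aryl ether
Conditions: [Pd(μ-OAc)(κ2-C,N-C6H4CH2NMe2)]2 (5 mol %), 7 (3 equiv, excess recovered), CH2Cl2, 25 °C
Reagents that add atoms: none
Why: Proposed new method: a divalent-palladium palladacycle-catalysed anti-SN2' aryloxylation that makes a tertiary allyl aryl ether from a cyclic secondary imidate with a trisubstituted alkene; the imidate nitrogen and the C1=C2 alkene chelate palladium on the face of the pseudoaxial C3–O bond (the isopropyl face), a phenol oxygen of 7 (the two are equivalent) adds to the methyl-bearing C1 from the opposite face (Markovnikov anti-oxypalladation), and syn β-oxygen elimination expels trichloroacetamide, so the new C1–O bond is trans to isopropyl (1R); the closest known reaction is the Overman-type palladacycle-catalysed SN2' etherification of primary (Z)-allylic trichloroacetimidates with phenols, which has not been shown for trisubstituted cyclic alkenes or for tertiary ether formation.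

**Step 5**
Reactants: 8 tertiary allyl aryl ether
Product: 10 target, via dienone 9 (not isolated)
Conditions: PhNEt2, 130 °C, argon
Reagents that add atoms: none
Why: Aromatic Claisen rearrangement: the suprafacial [3,3] shift through a boat transition state delivers the only free ortho carbon to C3 on the face that carried oxygen, so the aryl group ends up trans to isopropyl (new centre S), and dienone 9 enolises to the phenol.

## Compound list

1 | (−)-menthone, (2S,5R)-5-methyl-2-(propan-2-yl)cyclohexan-1-one | C[C@H]1CC(=O)[C@H](C(C)C)CC1 | starting material
2 | lithium (3R,6S)-3-methyl-6-(propan-2-yl)cyclohex-1-en-1-olate (kinetic enolate) | C[C@H]1C=C(O[Li])[C@H](C(C)C)CC1 | intermediate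
3 | trimethyl{[(3R,6S)-3-methyl-6-(propan-2-yl)cyclohex-1-en-1-yl]oxy}silane | C[C@H]1C=C(O[Si](C)(C)C)[C@H](C(C)C)CC1 | intermediate
4 | (S)-piperitone, (6S)-3-methyl-6-(propan-2-yl)cyclohex-2-en-1-one | CC1=CC(=O)[C@H](C(C)C)CC1 | intermediate
5 | cis-piperitol, (1R,6S)-3-methyl-6-(propan-2-yl)cyclohex-2-en-1-ol (OH cis to isopropyl) | CC1=C[C@H](O)[C@H](C(C)C)CC1 | intermediate
6 | (1R,6S)-3-methyl-6-(propan-2-yl)cyclohex-2-en-1-yl 2,2,2-trichloroethanimidate | CC1=C[C@H](OC(=N)C(Cl)(Cl)Cl)[C@H](C(C)C)CC1 | intermediate
7 | magnolol, 5,5'-di(prop-2-en-1-yl)-[1,1'-biphenyl]-2,2'-diol | C=CCc1ccc(O)c(-c2cc(CC=C)ccc2O)c1 | starting material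
8 | 2'-{[(1R,4S)-1-methyl-4-(propan-2-yl)cyclohex-2-en-1-yl]oxy}-5,5'-di(prop-2-en-1-yl)-[1,1'-biphenyl]-2-ol (aryloxy trans to isopropyl) | C=CCc1ccc(O)c(-c2cc(CC=C)ccc2O[C@@]3(C)C=C[C@H](C(C)C)CC3)c1 | intermediate
9 | 2-[2-hydroxy-5-(prop-2-en-1-yl)phenyl]-6-[(1S,6S)-3-methyl-6-(propan-2-yl)cyclohex-2-en-1-yl]-4-(prop-2-en-1-yl)cyclohexa-2,4-dien-1-one (configuration at carbon 6 of the dienone not defined; it is lost on enolisation) | O=C1C(c2cc(CC=C)ccc2O)=CC(CC=C)=CC1[C@@H]3C=C(C)CC[C@H]3C(C)C | intermediate
10 | 3-[(1S,6S)-3-methyl-6-(propan-2-yl)cyclohex-2-en-1-yl]-5,5'-di(prop-2-en-1-yl)-[1,1'-biphenyl]-2,2'-diol (aryl trans to isopropyl) | C=CCc1ccc(O)c(-c2cc(CC=C)cc([C@@H]3C=C(C)CC[C@H]3C(C)C)c2O)c1 | target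

## Step count and risks

Total steps: 5. Longest linear sequence: 5 (1 → 4 → 5 → 6 → 8 → 10); magnolol 7 enters at step 4.

**Step 4 (the proposed new step)** is the most likely to fail. The phenol of 7 is ortho-arylated and must attack a fully substituted carbon. The trisubstituted alkene binds palladium weakly. The imidate may instead ionise (stereorandom ethers or C-alkylation) or rearrange to an allylic trichloroacetamide. The fallback uses known chemistry and sets out from 5: 5 and 7 (3 equiv) are treated with BF3·OEt2 on alumina (or catalytic p-TsOH) in CH2Cl2 at −10 °C. This is the acid-mediated Friedel–Crafts terpenylation of phenols used for menthadienol–resorcinol couplings. The allyl cation is attacked by the carbon ortho to the hydroxyl at C3, anti to the isopropyl group. It comes back to the route at 10, bypassing 6 and 8, and makes no new compound.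

**Step 5** may fail because the cyclic allyl unit forces a boat transition state. The strained tertiary ether can instead eliminate to p-menthadienes plus 7, or ionise under the influence of the neighbouring free phenol. The fallback sets out from 8 and replaces the thermal pericyclic shift by a Lewis-acid-triggered O-to-C migration: Et2AlCl (2.2 equiv), CH2Cl2/hexane, −78 °C. The aryloxyaluminate–allyl cation pair recombines at the ortho carbon, with C3 attacked anti to isopropyl under substrate control. It comes back at 10 and makes no new compound.

**Step 3** may fail because 6 is a secondary allylic imidate of a well-stabilised cation and may ionise or rearrange on handling. The fallback sets out from 4 and changes both the leaving group and the substitution mechanism: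
- Luche reduction (NaBH4, CeCl3·7H2O, MeOH, −20 °C) gives mainly trans-piperitol F1, separated from 5.
- ClCO2Me and pyridine in CH2Cl2 give trans-piperityl methyl carbonate F2.
- Tsuji–Trost etherification of F2 with 7 (Pd(PPh3)4, 5 mol %, THF, 0 to 25 °C) follows: zerovalent palladium ionises anti to the carbonate, which places it on the isopropyl face, and the phenoxide attacks C1 anti to palladium.
- The result is the same trans tertiary ether, so the fallback comes back at 8. Attack at the other allyl terminus is the expected side reaction and that isomer is removed by chromatography.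

## Further compounds

F1 | step 3 | trans-piperitol, (1S,6S)-3-methyl-6-(propan-2-yl)cyclohex-2-en-1-ol | CC1=C[C@@H](O)[C@H](C(C)C)CC1
F2 | step 3 | methyl (1S,6S)-3-methyl-6-(propan-2-yl)cyclohex-2-en-1-yl carbonate | CC1=C[C@@H](OC(=O)OC)[C@H](C(C)C)CC1
F0 | step 4 | none | none
F0 | step 5 | none | none
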